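## The problem

Compound 17 is a (2S)-flavanone whose ring A is a hexasubstituted phloroglucinol: O1 on C8a, free hydroxyls on C5 and C7, a prenyl group on C8, a (2R)-2-hydroxy-3-methylbut-3-enyl chain on C6, and the C4 carbonyl of ring C on C4a. C6 and C8 are both flanked by two oxygens and are chemically alike, so neither two different carbon substituents nor the O1–C2 bond can be placed on a preformed phloroglucinol with reliable positional control; the positions have to be fixed while ring A is made. The two stereocenters, C2 and the side-chain carbinol, lie seven bonds apart across an aromatic ring and cannot direct each other, so each needs its own source of asymmetry. C2 is configurationally fragile, because a C3 enolate expels O1 (flavanone–chalcone opening), which forbids strong base once ring C carries its aryl group. Acid is no kinder, since a prenyl group beside a free phenol closes to a chroman and the allylic carbinol can ionise, and hydrogenolysis is excluded by three alkenes; protecting groups must therefore be few and removable under buffered, neutral conditions. What makes a late construction of ring A possible is that O1 and the C5 and C7 oxygens sit on alternate carbons like those of a folded triketide: if ring C exists first as a 2-aryl-2,3-dihydropyran-4-one, C4a is the alpha carbon of its vinylogous ester and becomes nucleophilic once the chain carbon on C8a (the future C8) is enolised, and the carbinol oxygen stands gamma to C5, so the C5 acyl carbon can be stored as a γ-lactone of that very carbinol.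

## Retrosynthesis

**17 ⇒ 16 (O–Si on ring B).** Only the ring B phenol is masked at the end, as the triisopropylsilyl ether 16. A silyl ether is preferred to an acetal because buffered fluoride spares the prenyl phenol, the allylic carbinol and C2, whereas acetal cleavage needs acid. The carbinol needs no protecting group in 16, for the reason given in the next paragraph. The forward step only has to avoid free phenoxide and strong base.

**16 ⇒ 15 (C4a–C5; ring A opened; the side-chain oxygen returned to C5 as a γ-lactone).** This is the strategic cut. Its neighbours (C4–C4a, O1–C8a or O1–C2) all leave a fully substituted ring A to be made by substitution chemistry, with the C6/C8 ambiguity unresolved. Cutting C4a–C5 unfolds ring A into a chain on C8a of an intact ring C: C8 with its prenyl group, the C7 ketone, C6 with its side chain, and the C5 acyl carbon. Because the carbinol oxygen is gamma to C5, the acyl group is carried as the lactone of that carbinol. Precursor 15 is then an isomer of 16, no protecting group is spent on the alcohol, an open hydroxy ester (which would lactonise anyway) is avoided, and the s-cis lactone is a better acyl donor than an open ester. 15 holds only the two stereocenters of the target and no aromatic ring A. The forward reaction must make the C8 enolate of 15 react at C4a through the C8a=C4a double bond, with a base too weak to enolise C3.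

**15 ⇒ 13 + 6 (C8–C8a).** The chain could also be cut at C7–C8, but that would mean acylating the gamma carbon of a ring C ketone that is deprotonated kinetically at C3, next to the C2 stereocenter, with an acyl donor that carries an acidic hydrogen and would form a ketene. Cutting C8–C8a turns the polarity problem around. C8 becomes the terminal carbon of the dianion of acyl lactone 13, a site of unambiguous nucleophilicity, and ring C is supplied as the 4-methoxy-5,6-dihydropyran-2-one 6, whose lactone carbonyl carbon becomes C8a. Acid then transposes the adduct to the dihydropyran-4-one. Both fragments are small and carry one stereocenter each, so the route is convergent. The forward step needs carbonyl addition to 6 to outrun deprotonation of 6, and the acid stage must close the pyranone through the C2 hydroxyl.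

**6 ⇒ 2 + 4 (C2–C3 and O1–C8a); 2 ⇒ 1; 4 ⇒ 3.** Lactone 6 is the hetero-Diels–Alder adduct of aldehyde 2 and Brassard's diene 4. This cut creates C2 by a catalytic enantioselective reaction on an achiral aromatic aldehyde, which is simpler than any later enantioselective closure of O1–C2. Aldehyde 2 is the silyl ether of 1, and diene 4 is the silyl dienolate of ester 3. The forward reaction must show high facial selectivity with an electron-rich aldehyde.

**13 ⇒ 11 + 12 (C8–CH2 of the prenyl group); 11 ⇒ 10 (C6–C7).** The prenyl group is attached by alkylating the dianion of acetyl lactone 11 with prenyl bromide 12, which fixes it on the carbon that becomes C8. Acetyl lactone 11 comes from C-acetylation of lactone 10. Building the C7–C8 unit in two steps from cheap reagents is preferred to acylating 10 with a preformed unsaturated acid derivative that would have to be made separately. Both steps are enolate reactions of a γ-lactone and leave its stereocenter alone.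

**10 ⇒ 9 ⇒ 7 (C=CH2, then C–CH3).** The carbinol center cannot be induced from C2, so it is taken from the chiral pool. The carboxyl group of (R)-lactone acid 7 is turned into the isopropenyl group through methyl ketone 9. The oxygen, the CH2 group and the configuration of the future side chain are all present in 7, and its lactone ring is the very ring that serves as acyl donor in the key step. The forward steps must not enolise the ketone of 9 toward the stereocenter.

## Roads not taken

**Alternative 1:** The cut runs through C8–C8a and C6–C7. In the forward direction cyclobutenone A1, which carries the chiral side chain and a methoxymethyl enol ether, is heated with siloxyalkyne A2. Thermal ring opening, [2+2] addition to the alkyne, a second ring opening and 6π closure give phenol A3 with the C8a hydroxyl free, C7 silylated and C5 as its methoxymethyl ether.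
- Merits: the benzannulation is an established reaction class, every substituent is placed by the connectivity of the two partners, and the three oxygens emerge differentiated. It answers the positional problem as cleanly as the chosen plan and with better precedent for the ring-forming event itself.
- Weak points: A3 still lacks ring C. C4a must be acylated to complete a hexasubstituted benzene, the C2–C3 unit attached, and O1–C2 closed enantioselectively by an oxa-Michael reaction, which without an activating group is poorly controlled and runs under the basic conditions that equilibrate C2. A1 is itself a multistep target, and two different acid-labile groups must come off at the end beside the prenyl phenol.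
- Comparison: the chosen plan has an untested ring closure to set against a proven benzannulation. In return it forms C2 by a catalytic cycloaddition on a simple aldehyde, never has to form O1–C2 or C4–C4a late, and ends with a single deprotection.

**Alternative 2:** Here C3–C4 and O1–C2 are cut. Salicylaldehyde A4 is condensed with an orthoester to the methoxy ortho-quinone methide A6, and a chiral BINOL-derived phosphoric acid steers its inverse-demand [4+2] addition to styrene A5, giving the 2,4-cis-4-methoxyflavan A7.
- Merits: ring C and C2 are created in one catalytic, enantioselective and convergent step, ring B comes from a trivial styrene, and no base touches C2. In stereochemical reliability at C2 this road is at least the equal of the hetero-Diels–Alder step used here.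
- Weak points: A4 is a hexasubstituted benzene in which the whole positional problem of ring A, including the distinction between the C8a and C5 hydroxyls, must already be solved, so the hardest part of the molecule is merely moved into the starting material. A7 is at the wrong oxidation level: the C4 ether must be hydrolysed and the benzylic alcohol oxidised beside an electron-rich ring and prenyl-type alkenes, and a stereocenter is built at C4 only to be erased. A6 is flanked by a bulky silyl ether at C5, and the Brønsted acid threatens four silyl ethers and the prenyl group.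
- Comparison: against the elegance of that cycloaddition the chosen plan sets a ring A whose substitution pattern follows from the chain, and a ring C that is at the correct oxidation level from the start.

**Alternative 3:** The cut is C4–C4a. The (S)-3-aryloxy-3-arylpropanoic acid A8, after activation of its carboxyl group by an anhydride, acylates the only free position of its trioxygenated ring and closes ring C to flavanone A9.
- Merits: intramolecular Friedel–Crafts acylation of 3-aryloxypropanoic acids to chroman-4-ones is a known reaction class, the acylation has a single possible site, C2 is installed beforehand (for instance by Mitsunobu etherification of a chiral benzylic alcohol), and few steps follow ring closure. In precedent for the bond-forming step this road is ahead of the chosen one.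
- Weak points: the C2–O1 bond of A8 is a benzylic ether of an electron-rich phenol with a para-oxygenated ring B, so the acidic acylating medium can ionise it (loss of configuration) or eliminate it. The acetate on ring B damps this but must later be removed with base, which again puts C2 at risk. The same medium meets a prenyl group, an allylic silyl ether and two aryl silyl ethers. A8 also presupposes a pentasubstituted phenol in which the ether oxygen has been told apart from its neighbours, a problem that Alternative 1 solves and this road does not.
- Comparison: the chosen plan answers with conditions that are neither strongly acidic nor strongly basic once C2 exists, and with a ring A assembled from a chain. It pays with a key step that has no direct precedent.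

Key step: step 9

Assumption 1: the Ti(OiPr)4/(S)-BINOL catalyst is taken to deliver the diene to the Si face of aldehyde 2, which gives the 6S lactone; if a trial shows the opposite sense, (R)-BINOL is used and nothing else changes.
Assumption 2: compounds 11, 13, 14 and 15 are carried as mixtures of epimers and enol forms at the carbons that lie between two carbonyl groups, since these carbons become sp2 in ring A.
Assumption 3: flavanone numbering (O1, C2–C4, C4a, C5–C8, C8a) is used for the corresponding atoms of all intermediates.

## Route

Step 1
Reactants: 1 4-hydroxybenzaldehyde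
Product: 2 4-(triisopropylsilyloxy)benzaldehyde
Conditions: iPr3SiCl, imidazole, DMF, 25 °C
Reagents that add atoms: triisopropylsilyl chloride, CC(C)[Si](Cl)(C(C)C)C(C)C
Why: Silyl ether formation on a phenol with imidazole as base; the bulky aryl silyl ether should survive lithium enolates, dilute acid and the magnesium/amine conditions and leave with buffered fluoride.

Step 2
Reactants: 3 methyl (E)-3-methoxybut-2-enoate
Product: 4 1,3-dimethoxy-1-(trimethylsilyloxy)buta-1,3-diene (Brassard's diene)
Conditions: LiN(iPr)2, THF, −78 °C; Me3SiCl, −78 → 25 °C
Reagents that add atoms: chlorotrimethylsilane, C[Si](C)(C)Cl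
Why: Gamma-deprotonation of the vinylogous carbonate and O-silylation of the dienolate give the silyl ketene acetal diene, which is used after removal of LiCl and solvent.

Step 3
Reactants: 2 4-(triisopropylsilyloxy)benzaldehyde; 4 Brassard's diene
Product: 6 (6S)-4-methoxy-6-[4-(triisopropylsilyloxy)phenyl]-5,6-dihydro-2H-pyran-2-one, via silyl aldol adduct 5 (not isolated)
Conditions: Ti(OiPr)4 (10 mol %), (S)-BINOL (11 mol %), 4 Å MS, toluene, −20 → 0 °C; then CF3CO2H (cat.), CH2Cl2, 0 °C
Reagents that add atoms: none
Why: Catalytic asymmetric hetero-Diels–Alder reaction of Brassard's diene, which on the titanium BINOLate runs as a Mukaiyama aldol addition to the Si face of the bound aldehyde (this sets 6S, the future C2) followed by acid-induced lactonisation of 5 with loss of the silyl group and methanol.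

Step 4
Reactants: 7 (2R)-5-oxooxolane-2-carboxylic acid
Product: 9 (5R)-5-acetyloxolan-2-one, via acid chloride 8 (not isolated)
Conditions: (COCl)2, DMF (cat.), CH2Cl2, 0 → 25 °C; then Me2CuLi, Et2O/THF, −78 °C
Reagents that add atoms: lithium dimethylcuprate (Me2CuLi), [Li+].C[Cu-]C
Why: Acid chloride formation followed by ketone synthesis with a Gilman cuprate, which stops at the ketone and leaves the lactone alone at −78 °C; the stereocenter is not involved.

Step 5
Reactants: 9 (5R)-5-acetyloxolan-2-one
Product: 10 (5R)-5-(prop-1-en-2-yl)oxolan-2-one
Conditions: Zn, CH2Br2, TiCl4, THF/CH2Cl2, 0 → 25 °C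
Reagents that add atoms: dibromomethane, BrCBr
Why: Takai–Lombardo methylenation; the non-basic gem-dimetallic reagent should convert the ketone into the 1,1-disubstituted alkene without enolising the adjacent oxygen-bearing stereocenter and without attacking the lactone.

Step 6
Reactants: 10 (5R)-5-(prop-1-en-2-yl)oxolan-2-one
Product: 11 (5R)-3-acetyl-5-(prop-1-en-2-yl)oxolan-2-one
Conditions: LiN(SiMe3)2 (2.2 equiv), THF, −78 °C; 1-acetylimidazole, −78 → −30 °C; AcOH
Reagents that add atoms: 1-acetylimidazole, CC(=O)n1ccnc1
Why: Claisen-type C-acylation of the lithium lactone enolate by an N-acylimidazole; the second equivalent of base stores the product as its enolate and so prevents double acylation, and the new center between the two carbonyls is an inconsequential epimer mixture.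

Step 7
Reactants: 11 (5R)-3-acetyl-5-(prop-1-en-2-yl)oxolan-2-one; 12 prenyl bromide (1-bromo-3-methylbut-2-ene)
Product: 13 (5R)-3-(5-methylhex-4-enoyl)-5-(prop-1-en-2-yl)oxolan-2-one
Conditions: LiN(iPr)2 (2.1 equiv), THF, −78 → 0 °C; 12, −78 → 0 °C; AcOH
Reagents that add atoms: none
Why: Gamma-alkylation of a 1,3-dicarbonyl dianion: the second deprotonation takes place at the acetyl methyl group and only this more basic terminus is alkylated by the allylic bromide (SN2), which places the future prenyl group on the future C8.

Step 8
Reactants: 13 (5R)-3-(5-methylhex-4-enoyl)-5-(prop-1-en-2-yl)oxolan-2-one; 6 (6S)-4-methoxy-6-[4-(triisopropylsilyloxy)phenyl]-5,6-dihydro-2H-pyran-2-one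
Product: 15 (5R)-3-{5-methyl-2-[(2S)-4-oxo-2-(4-triisopropylsilyloxyphenyl)-3,4-dihydro-2H-pyran-6-yl]hex-4-enoyl}-5-(prop-1-en-2-yl)oxolan-2-one, via ring-opened hydroxy enone 14 (not isolated)
Conditions: 13 (2.2 equiv), LiN(iPr)2 (4.4 equiv), THF, −78 → 0 °C; 6, −78 → −20 °C; AcOH; then 1 M HCl, THF, 0 → 25 °C
Reagents that add atoms: water, O
Why: The terminal carbanion of the dianion of 13 is acylated by the lactone carbonyl of 6 (Claisen-type acylation of a dianion by a vinylogous carbonate), giving 14 after protonation; in dilute acid the C2 hydroxyl adds to the new ketone, water is lost through the methoxy-stabilised oxocarbenium ion, and its hydrolysis (Stork–Danheiser-type transposition) leaves the dihydropyran-4-one. The C2–O bond is never broken, so the 2S configuration of 6 is carried into 15.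

Step 9
Reactants: 15 (5R)-3-{5-methyl-2-[(2S)-4-oxo-2-(4-triisopropylsilyloxyphenyl)-3,4-dihydro-2H-pyran-6-yl]hex-4-enoyl}-5-(prop-1-en-2-yl)oxolan-2-one
Product: 16 (2S)-5,7-dihydroxy-6-[(2R)-2-hydroxy-3-methylbut-3-enyl]-8-(3-methylbut-2-enyl)-2-(4-triisopropylsilyloxyphenyl)chroman-4-one
Conditions: MgBr2·OEt2 (3 equiv), Et3N (4 equiv), CH2Cl2 (0.01 M), 0 → 25 °C; then 1 M HCl, 0 °C
Reagents that add atoms: none
Why: Proposed new method: Et3N with MgBr2 reversibly enolises 15 at C6 and at C8; the C8 enolate is delocalised through C8a=C4a into the ring C carbonyl, so C4a gains nucleophilic character, while magnesium bound to the C7 oxygen and the lactone carbonyl holds C5 over C4a and activates it. C4a adds to C5 in a 6-(enolexo)-exo-trig closure, the tetrahedral intermediate expels the side-chain alkoxide, and enolisation at C4a–H and C6–H gives the aromatic 5,7-dihydroxy ring A, which makes the sequence irreversible. The closest known reactions are the base- or Mg(OMe)2-mediated Claisen cyclisation of 3,5,7-triketo esters to acylphloroglucinols and the closure of pyranone-masked polyketides to chromones; new here is the use of the alpha carbon of a chiral dihydropyranone dienolate with ring C kept intact. No stereocenter is formed: C2 and the carbinol are spectators and the epimeric centers C6 and C8 of 15 become sp2. C- rather than O-acylation follows from ring size, since C4a is the only nucleophilic atom that reaches C5 through a six-membered transition state (C8 would close a four-membered ring, and attack of C6 on C4 would give a strained bridgehead alkene). Retention of the 2S center requires that no C3 enolate forms, which the weak amine base and the far more acidic C6–H and C8–H should secure. The s-cis lactone is a better acyl donor than an open ester and the reaction is an isomerisation that sets nothing free from the substrate.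

Step 10
Reactants: 16 (2S)-5,7-dihydroxy-6-[(2R)-2-hydroxy-3-methylbut-3-enyl]-8-(3-methylbut-2-enyl)-2-(4-triisopropylsilyloxyphenyl)chroman-4-one
Product: 17 (2S)-5,7-dihydroxy-6-[(2R)-2-hydroxy-3-methylbut-3-enyl]-2-(4-hydroxyphenyl)-8-(3-methylbut-2-enyl)chroman-4-one
Conditions: Bu4NF, AcOH, THF, 0 °C
Reagents that add atoms: none
Why: Fluoride-induced cleavage of the aryl silyl ether; acetic acid buffers the phenoxides so that no C3 enolate and no ring C opening can arise, and the allylic alcohol, the prenyl group and C2 should stay untouched.

## Compound list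

1 | 4-hydroxybenzaldehyde | O=Cc1ccc(O)cc1 | starting material
2 | 4-(triisopropylsilyloxy)benzaldehyde | O=Cc1ccc(O[Si](C(C)C)(C(C)C)C(C)C)cc1 | intermediate
3 | methyl (E)-3-methoxybut-2-enoate | CO/C(C)=C/C(=O)OC | starting material
4 | 1,3-dimethoxy-1-(trimethylsilyloxy)buta-1,3-diene (Brassard's diene, ketene acetal geometry not assigned) | C=C(OC)C=C(OC)O[Si](C)(C)C | intermediate
5 | methyl (2E,5S)-3-methoxy-5-[4-(triisopropylsilyloxy)phenyl]-5-(trimethylsilyloxy)pent-2-enoate | COC(=O)/C=C(/OC)C[C@H](O[Si](C)(C)C)c1ccc(O[Si](C(C)C)(C(C)C)C(C)C)cc1 | intermediate (not isolated)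
6 | (6S)-4-methoxy-6-[4-(triisopropylsilyloxy)phenyl]-5,6-dihydro-2H-pyran-2-one | O=C1C=C(OC)C[C@@H](c2ccc(O[Si](C(C)C)(C(C)C)C(C)C)cc2)O1 | intermediate
7 | (2R)-5-oxooxolane-2-carboxylic acid | O=C(O)[C@H]1CCC(=O)O1 | starting material
8 | (2R)-5-oxooxolane-2-carbonyl chloride | O=C(Cl)[C@H]1CCC(=O)O1 | intermediate (not isolated)
9 | (5R)-5-acetyloxolan-2-one | CC(=O)[C@H]1CCC(=O)O1 | intermediate
10 | (5R)-5-(prop-1-en-2-yl)oxolan-2-one | C=C(C)[C@H]1CCC(=O)O1 | intermediate
11 | (5R)-3-acetyl-5-(prop-1-en-2-yl)oxolan-2-one (C3 epimers) | C=C(C)[C@H]1CC(C(C)=O)C(=O)O1 | intermediate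
12 | prenyl bromide (1-bromo-3-methylbut-2-ene) | CC(C)=CCBr | starting material
13 | (5R)-3-(5-methylhex-4-enoyl)-5-(prop-1-en-2-yl)oxolan-2-one (C3 epimers) | C=C(C)[C@H]1CC(C(=O)CCC=C(C)C)C(=O)O1 | intermediate
14 | (5R)-3-[(4E,7S)-7-hydroxy-5-methoxy-2-(3-methylbut-2-enyl)-3-oxo-7-(4-triisopropylsilyloxyphenyl)hept-4-enoyl]-5-(prop-1-en-2-yl)oxolan-2-one (epimers at the two acidic carbons) | C=C(C)[C@H]1CC(C(=O)C(CC=C(C)C)C(=O)/C=C(/OC)C[C@H](O)c2ccc(O[Si](C(C)C)(C(C)C)C(C)C)cc2)C(=O)O1 | intermediate (not isolated)
15 | (5R)-3-{5-methyl-2-[(2S)-4-oxo-2-(4-triisopropylsilyloxyphenyl)-3,4-dihydro-2H-pyran-6-yl]hex-4-enoyl}-5-(prop-1-en-2-yl)oxolan-2-one (epimers at the two acidic carbons) | C=C(C)[C@H]1CC(C(=O)C(CC=C(C)C)C2=CC(=O)C[C@@H](c3ccc(O[Si](C(C)C)(C(C)C)C(C)C)cc3)O2)C(=O)O1 | intermediate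
16 | (2S)-5,7-dihydroxy-6-[(2R)-2-hydroxy-3-methylbut-3-enyl]-8-(3-methylbut-2-enyl)-2-(4-triisopropylsilyloxyphenyl)chroman-4-one | C=C(C)[C@H](O)Cc1c(O)c(CC=C(C)C)c2c(c1O)C(=O)C[C@@H](c1ccc(O[Si](C(C)C)(C(C)C)C(C)C)cc1)O2 | intermediate
17 | (2S)-5,7-dihydroxy-6-[(2R)-2-hydroxy-3-methylbut-3-enyl]-2-(4-hydroxyphenyl)-8-(3-methylbut-2-enyl)chroman-4-one | C=C(C)[C@H](O)Cc1c(O)c(CC=C(C)C)c2c(c1O)C(=O)C[C@@H](c1ccc(O)cc1)O2 | target

## Step count and risks

Total step count: 10. Longest linear sequence: 7 steps (7 → 9 → 10 → 11 → 13 → 15 → 16 → 17, steps 4 to 10).

Least certain steps: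

**Step 9 (key step, the proposed new method).** Enolisation may rest at the acyl-lactone carbon C6, whose magnesium chelate makes the lactone carbonyl part of an enolate and leaves C4a unengaged, so that no ring closes. Forcing the reaction with more base or heat then invites loss of O1 by β-elimination from a C3 enolate (erosion of the 2S center) and opening of the allylic lactone by bromide.

Fallback by known chemistry, from 15 back to 16: ring C is opened on purpose (KOtBu, THF, 0 °C, retro-oxa-Michael) to the acyclic (E)-styryl triketo lactone F1, in which C4a is an ordinary doubly activated methylene. Mg(OMe)2 in MeOH then effects the classical Claisen cyclisation of a 3,5,7-triketo ester equivalent to the chalcone F2, and NaOAc in EtOH at reflux closes the flavanone by oxa-Michael addition. Because either ortho hydroxyl can add and no chiral influence is present, 16 would form together with its 2R epimer F3 and the 6-prenyl regioisomer F4. 16 is separated by preparative chromatography on a chiral phase, and F3 and F4 are returned to the equilibration through F2. This reserve route gives up the positional and stereochemical control that the key step is meant to provide.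

**Step 8.** The basic dianion may remove a C5 proton of 6, after which the lactone opens by elimination of its carboxylate instead of being attacked at the carbonyl. Addition–elimination at the methoxy-bearing carbon and, in the acid stage, closure of the tricarbonyl unit to a 4-pyranone are lesser risks.

Fallback, from 6 back to 14 and 15: 6 is opened with MeNH(OMe)·HCl/AlMe3 to the hydroxy Weinreb amide F5, which is silylated (Et3SiCl, imidazole) to the triethylsilyl ether F6. The dianion of 13 adds to F6 through a stable chelated tetrahedral intermediate and gives, after work-up, the ketone F7. 1 M HCl in THF removes the silyl group to give 14, which closes to 15 as in the main route.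

**Step 3.** The electron-rich aldehyde 2 may react sluggishly, so that the uncatalysed background reaction lowers the facial selectivity.

Fallback, from 2 back to 6: the cycloaddition is replaced by a stepwise sequence. The more nucleophilic bis-silyl dienolate of methyl acetoacetate (Chan's diene) is added to 2 in a vinylogous Mukaiyama aldol reaction under Ti(OiPr)4/BINOL catalysis, giving after acidic work-up the δ-hydroxy-β-keto ester F8. K2CO3 in MeOH closes the lactone to the dione F9, which would allow enrichment by recrystallisation if crystalline, and O-methylation (Me2SO4, K2CO3, acetone) gives 6.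

**Step 5.** Methylenation of the oxygen-flanked ketone may be incomplete, or the adjacent center may partly epimerise if the Lewis acidic mixture enolises the ketone.

Fallback, from 9 back to 10: MeMgBr with CeCl3 in THF at −78 °C adds to the ketone only and gives the tertiary alcohol F10. Dehydration with the Burgess reagent, which statistically and sterically favours elimination toward a methyl group, gives 10.

## Further compounds

F1 | step 9 | (5R)-3-[(6E)-2-(3-methylbut-2-enyl)-3,5-dioxo-7-(4-triisopropylsilyloxyphenyl)hept-6-enoyl]-5-(prop-1-en-2-yl)oxolan-2-one | C=C(C)[C@H]1CC(C(=O)C(CC=C(C)C)C(=O)CC(=O)/C=C/c2ccc(O[Si](C(C)C)(C(C)C)C(C)C)cc2)C(=O)O1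
F2 | step 9 | (2E)-1-{2,4,6-trihydroxy-3-[(2R)-2-hydroxy-3-methylbut-3-enyl]-5-(3-methylbut-2-enyl)phenyl}-3-(4-triisopropylsilyloxyphenyl)prop-2-en-1-one | C=C(C)[C@H](O)Cc1c(O)c(CC=C(C)C)c(O)c(C(=O)/C=C/c2ccc(O[Si](C(C)C)(C(C)C)C(C)C)cc2)c1O
F3 | step 9 | (2R)-5,7-dihydroxy-6-[(2R)-2-hydroxy-3-methylbut-3-enyl]-8-(3-methylbut-2-enyl)-2-(4-triisopropylsilyloxyphenyl)chroman-4-one | C=C(C)[C@H](O)Cc1c(O)c(CC=C(C)C)c2c(c1O)C(=O)C[C@H](c1ccc(O[Si](C(C)C)(C(C)C)C(C)C)cc1)O2
F4 | step 9 | (2RS)-5,7-dihydroxy-8-[(2R)-2-hydroxy-3-methylbut-3-enyl]-6-(3-methylbut-2-enyl)-2-(4-triisopropylsilyloxyphenyl)chroman-4-one | C=C(C)[C@H](O)Cc1c(O)c(CC=C(C)C)c(O)c2c1OC(c1ccc(O[Si](C(C)C)(C(C)C)C(C)C)cc1)CC2=O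
F5 | step 8 | (2E,5S)-5-hydroxy-N,3-dimethoxy-N-methyl-5-[4-(triisopropylsilyloxy)phenyl]pent-2-enamide | CON(C)C(=O)/C=C(/OC)C[C@H](O)c1ccc(O[Si](C(C)C)(C(C)C)C(C)C)cc1
F6 | step 8 | (2E,5S)-N,3-dimethoxy-N-methyl-5-(triethylsilyloxy)-5-[4-(triisopropylsilyloxy)phenyl]pent-2-enamide | CON(C)C(=O)/C=C(/OC)C[C@H](O[Si](CC)(CC)CC)c1ccc(O[Si](C(C)C)(C(C)C)C(C)C)cc1
F7 | step 8 | (5R)-3-[(4E,7S)-5-methoxy-2-(3-methylbut-2-enyl)-3-oxo-7-(triethylsilyloxy)-7-(4-triisopropylsilyloxyphenyl)hept-4-enoyl]-5-(prop-1-en-2-yl)oxolan-2-one | C=C(C)[C@H]1CC(C(=O)C(CC=C(C)C)C(=O)/C=C(/OC)C[C@H](O[Si](CC)(CC)CC)c2ccc(O[Si](C(C)C)(C(C)C)C(C)C)cc2)C(=O)O1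
F8 | step 3 | methyl (5S)-5-hydroxy-3-oxo-5-[4-(triisopropylsilyloxy)phenyl]pentanoate | COC(=O)CC(=O)C[C@H](O)c1ccc(O[Si](C(C)C)(C(C)C)C(C)C)cc1
F9 | step 3 | (6S)-6-[4-(triisopropylsilyloxy)phenyl]oxane-2,4-dione | O=C1CC(=O)C[C@@H](c2ccc(O[Si](C(C)C)(C(C)C)C(C)C)cc2)O1
F10 | step 5 | (5R)-5-(2-hydroxypropan-2-yl)oxolan-2-one | CC(C)(O)[C@H]1CCC(=O)O1
A1 | alternative 1 | 2-[(2R)-2-(tert-butyldimethylsilyloxy)-3-methylbut-3-enyl]-3-(methoxymethoxy)cyclobut-2-en-1-one | C=C(C)[C@H](O[Si](C)(C)C(C)(C)C)CC1=C(OCOC)CC1=O
A2 | alternative 1 | triisopropyl[(5-methylhex-4-en-1-ynyl)oxy]silane | CC(C)=CCC#CO[Si](C(C)C)(C(C)C)C(C)C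
A3 | alternative 1 | 4-[(2R)-2-(tert-butyldimethylsilyloxy)-3-methylbut-3-enyl]-5-(methoxymethoxy)-2-(3-methylbut-2-enyl)-3-(triisopropylsilyloxy)phenol | C=C(C)[C@H](O[Si](C)(C)C(C)(C)C)Cc1c(O[Si](C(C)C)(C(C)C)C(C)C)c(CC=C(C)C)c(O)cc1OCOC
A4 | alternative 2 | 5-[(2R)-2-(tert-butyldimethylsilyloxy)-3-methylbut-3-enyl]-4,6-bis(tert-butyldimethylsilyloxy)-2-hydroxy-3-(3-methylbut-2-enyl)benzaldehyde | C=C(C)[C@H](O[Si](C)(C)C(C)(C)C)Cc1c(O[Si](C)(C)C(C)(C)C)c(CC=C(C)C)c(O)c(C=O)c1O[Si](C)(C)C(C)(C)C
A5 | alternative 2 | tert-butyldimethyl(4-vinylphenoxy)silane | C=Cc1ccc(O[Si](C)(C)C(C)(C)C)cc1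
A6 | alternative 2 | 4-[(2R)-2-(tert-butyldimethylsilyloxy)-3-methylbut-3-enyl]-3,5-bis(tert-butyldimethylsilyloxy)-6-(methoxymethylidene)-2-(3-methylbut-2-enyl)cyclohexa-2,4-dien-1-one (methoxy ortho-quinone methide) | C=C(C)[C@H](O[Si](C)(C)C(C)(C)C)CC1=C(O[Si](C)(C)C(C)(C)C)C(=COC)C(=O)C(CC=C(C)C)=C1O[Si](C)(C)C(C)(C)C
A7 | alternative 2 | (2S)-2,4-cis-4-methoxyflavan with tert-butyldimethylsilyl ethers on O5, O7, the ring B oxygen and the carbinol, the side chain on C6 and prenyl on C8 | C=C(C)[C@H](O[Si](C)(C)C(C)(C)C)Cc1c(O[Si](C)(C)C(C)(C)C)c(CC=C(C)C)c2c(c1O[Si](C)(C)C(C)(C)C)[C@@H](OC)C[C@@H](c1ccc(O[Si](C)(C)C(C)(C)C)cc1)O2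
A8 | alternative 3 | (3S)-3-(4-acetoxyphenyl)-3-{4-[(2R)-2-(tert-butyldimethylsilyloxy)-3-methylbut-3-enyl]-3,5-bis(tert-butyldimethylsilyloxy)-2-(3-methylbut-2-enyl)phenoxy}propanoic acid | C=C(C)[C@H](O[Si](C)(C)C(C)(C)C)Cc1c(O[Si](C)(C)C(C)(C)C)c(CC=C(C)C)c(O[C@@H](CC(=O)O)c2ccc(OC(C)=O)cc2)cc1O[Si](C)(C)C(C)(C)C
A9 | alternative 3 | (2S)-2-(4-acetoxyphenyl)-5,7-bis(tert-butyldimethylsilyloxy)-6-[(2R)-2-(tert-butyldimethylsilyloxy)-3-methylbut-3-enyl]-8-(3-methylbut-2-enyl)chroman-4-one | C=C(C)[C@H](O[Si](C)(C)C(C)(C)C)Cc1c(O[Si](C)(C)C(C)(C)C)c(CC=C(C)C)c2c(c1O[Si](C)(C)C(C)(C)C)C(=O)C[C@@H](c1ccc(OC(C)=O)cc1)O2
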